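## Structural features

The target is a terphenyl made of three phloroglucinol rings: terminal ring A (O-sulfate on A2, hydroxyls on A4 and A6), central ring B (hydroxyls on B2, B4 and B6, hydrogen on B5) and terminal ring C (hydroxyls on C2, C4 and C6), joined by the bonds A1–B1 and B3–C1. Each aryl–aryl bond is flanked by four oxygen substituents, and all three rings are very electron-rich. There is no sp3 stereocentre. The A1–B1 axis is formally stereogenic, because ring A (A2 sulfate against A6 hydroxyl) and ring B (B2 against B6) are both unsymmetrical about it; the B3–C1 axis is not, since ring C is symmetric. The fragile groups are the aryl sulfate monoester (lost in acid or with Lewis acids, stable to base, fluoride and hydrogenolysis) and the free polyphenol (air-sensitive). The real difficulty is twofold: one sulfate must go onto one of nine oxygens, at a hindered ortho position of a terminal ring where direct sulfation of the free nonaol would prefer the exposed para hydroxyls, and the A1–B1 bond is a tetra-ortho-oxygenated biaryl bond. The feature exploited is the oxygen pattern of ring A around the aryl-bearing carbon A1: A1 and A6 can be the two carbons of an aryl ynol silyl ether, and A2–A3–A4–A5 the four carbons of a 3-alkoxycyclobutenone. Ring A is then born with three chemically different oxygens (free hydroxyl on A2 from a ketene carbonyl, silyl ether on A6, benzyl ether on A4), and the A1–B1 bond is never made by coupling.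

## Logic of the disconnections

21 ⇒ 19 ⇒ 18 ⇒ 17. The cuts are seven O–benzyl bonds, the A6 O–Si bond and the A2 O–S bond. They are made last because the sulfate tolerates hydrogenolysis and fluoride but nothing acidic. The gain is that all site selection is transferred to 17, which must carry exactly one free hydroxyl, on A2. The demand on the forward steps is that sulfation precedes both deprotections and that no acid is used until the final proton exchange.

17 ⇒ 11 + 13 (key disconnection). Three ring A bonds are cut: A1–A2, A5–A6 and A2–A3. This is chosen because it dissolves ring A into an ynol silyl ether (A1, A6) and a cyclobutenone (A2–A5), and so removes both real difficulties at once. The crowded A1–B1 bond becomes an unhindered aryl–alkynyl bond. The three oxygens of ring A arrive from three different functional groups, so the sulfate site is fixed by construction. The demand is a regiospecific ketene–alkyne union at an alkyne carbon next to a di-ortho-substituted aryl group. In one sentence: ring A is grown by benzannulation of 13 onto 11.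

11 ⇒ 8 ⇒ 7. The cuts are the C(sp)–O bond and the terminal alkyne carbon. The ynol ether is traced to a terminal alkyne by acetylide oxidation and silylation, and the alkyne to an aryl aldehyde by one-carbon homologation. The gain is a robust, crystalline-type biaryl aldehyde as the storage point. The demand is strong-base chemistry at low temperature that leaves six benzyl ethers untouched.

7 ⇒ 4 + 6. The cut is the B3–C1 biaryl bond. It is made here because ring C is symmetric, so this axis carries no selectivity problem and an ordinary cross-coupling suffices. The gain is two monocyclic partners. The demand is a catalyst able to form a tetra-ortho-alkoxy biaryl before the boronic acid decomposes.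

4 and 6 ⇒ 2 ⇒ 1. The cuts are C–CHO, C–B and C–Br bonds. Both partners come from one bromide, which comes from one symmetric triether. The gain is a single aromatic starting material for rings B and C. The demand is clean monobromination and monoformylation, which the symmetry of 1 and 2 supports.

13 ⇒ 12. The cut is the vinylogous ester O–alkyl bond. An ethyl group is exchanged for benzyl so that the A4 oxygen is released in the final hydrogenolysis. The demand is an exchange that does not open the strained ring.

## Other disconnections considered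

Alternative 1: The first idea is to cut both biaryl bonds and assemble the terphenyl by two successive Suzuki–Miyaura couplings. The dibromide A1 would be coupled with 6 and then with the ring A boronic acid A2, which carries one ortho oxygen as a methoxymethyl ether, to give terphenyl A3; acetal removal, sulfation and hydrogenolysis would follow. The two bromines of A1 are equivalent, so the first coupling has to be stopped statistically. The second coupling must form another tetra-ortho-oxygenated bond on an already crowded ring. A2 needs a phloroglucinol protected in a two-to-one pattern, which is itself a statistical problem, and boronic acids of this type protodeboronate readily. The chosen plan forms only one such bond by coupling and obtains the oxygen differentiation from the ring construction.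

Alternative 2: The sulfate itself could serve as a temporary bridge. The diaryl sulfate A4, linking the ring A oxygen to the B6 oxygen, would be closed by intramolecular palladium-catalysed arylation to the seven-membered cyclic sulfate A5, and hydroxide would open the bridge to an aryl sulfate. The opening is the weak point: attack at sulfur can expel either aryloxide, both are di-ortho-substituted phloroglucinol oxygens of nearly equal leaving-group ability, and nothing in A5 biases the two S–O bonds. A seven-membered closure that creates a tetra-ortho axis is also less favourable than the six-membered lactone cases on which bridge strategies rest. The chosen plan fixes the sulfate site unambiguously.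

Alternative 3: Ring A could be folded from a masked poly-β-carbonyl chain. The triketide ester A6, carrying the biaryl on C2, would undergo Claisen cyclisation (C6 onto the ester carbon) to the aryl phloroglucinol A7. This builds the ring in its biosynthetic sense, but all three ring A oxygens emerge as free hydroxyls, and the exposed para hydroxyl of A7 would be sulfated before the hindered ortho ones. Assembly of A6 requires acylation of a very hindered arylacetate, and closure to a pyranone through oxygen competes with the Claisen mode. The chosen benzannulation is shorter and delivers the oxygens already distinguished.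

Key step: step 8

Assumptions: the SMILES carries no axial descriptor, so the A1–B1 axis is treated as unspecified and all intermediates are made as racemates. Compounds 1 and 12 are taken as catalogue compounds. The target is drawn as the free hydrogen sulfate; it is carried as its potassium salt and the acid form is released only in the last operation.

## Steps

Step 1
Reactants: 1 1,3,5-tris(benzyloxy)benzene
Product: 2 1,3,5-tris(benzyloxy)-2-bromobenzene
Conditions: NBS (1.0 equiv), CH2Cl2, −40 → 0 °C
Reagents that add atoms: N-bromosuccinimide, O=C1CCC(=O)N1Br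
Why: Electrophilic aromatic bromination; the three ring positions of 1 are equivalent and far more nucleophilic than the benzyl rings, and one equivalent of reagent at low temperature should stop at the monobromide because the halogen deactivates and crowds the remaining sites.

Step 2
Reactants: 2 1,3,5-tris(benzyloxy)-2-bromobenzene
Product: 4 2,4,6-tris(benzyloxy)-3-bromobenzaldehyde, via aryl iminium chloride 3 (not isolated)
Conditions: POCl3 (1.5 equiv), DMF, 0 → 60 °C; then ice/H2O
Reagents that add atoms: N,N-dimethylformamide, CN(C)C=O; water, O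
Why: Vilsmeier–Haack formylation; the two free positions of 2 are equivalent and each is ortho, ortho and para to an alkoxy group, so a single aldehyde should form after hydrolysis of 3, and the aryl bromide and benzyl ethers are inert to the chloroiminium salt.

Step 3
Reactants: 2 1,3,5-tris(benzyloxy)-2-bromobenzene
Product: 6 [2,4,6-tris(benzyloxy)phenyl]boronic acid, via aryllithium 5 (not isolated)
Conditions: n-BuLi (1.05 equiv), THF, −78 °C; B(OMe)3, −78 °C → rt; then 1 M HCl, 0 °C, brief
Reagents that add atoms: trimethyl borate, COB(OC)OC; water, O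
Why: Bromine–lithium exchange at −78 °C is much faster than benzylic deprotonation or Wittig rearrangement, 5 is stabilised by the two flanking oxygens, and borate trapping followed by short mild hydrolysis should give the boronic acid before protodeboronation sets in.

Step 4
Reactants: 4 2,4,6-tris(benzyloxy)-3-bromobenzaldehyde; 6 [2,4,6-tris(benzyloxy)phenyl]boronic acid (1.5 equiv)
Product: 7 2,2',4,4',6,6'-hexakis(benzyloxy)-[1,1'-biphenyl]-3-carbaldehyde
Conditions: Pd(OAc)2 (5 mol %), SPhos (10 mol %), K3PO4, toluene/H2O 10:1, 90 °C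
Reagents that add atoms: none
Why: Suzuki–Miyaura coupling with a dialkylbiarylphosphine ligand, the established system for tetra-ortho-substituted ortho-alkoxy biaryls; the aldehyde speeds oxidative addition into 4, excess 6 compensates for protodeboronation, and ring C is symmetric so the new axis carries no configuration.

Step 5
Reactants: 7 2,2',4,4',6,6'-hexakis(benzyloxy)-[1,1'-biphenyl]-3-carbaldehyde
Product: 8 2,2',4,4',6,6'-hexakis(benzyloxy)-3-ethynyl-1,1'-biphenyl
Conditions: dimethyl (1-diazo-2-oxopropyl)phosphonate, K2CO3, MeOH/THF, 0 °C → rt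
Reagents that add atoms: dimethyl (1-diazo-2-oxopropyl)phosphonate, COP(=O)(OC)C(=[N+]=[N-])C(C)=O
Why: Seyferth–Gilbert homologation in the Ohira–Bestmann form; methanolysis of the reagent gives the diazomethylphosphonate anion, which adds to the non-enolisable aldehyde, and the derived alkylidene carbene rearranges by 1,2-shift to the terminal alkyne under conditions that leave benzyl ethers untouched.

Step 6
Reactants: 8 2,2',4,4',6,6'-hexakis(benzyloxy)-3-ethynyl-1,1'-biphenyl
Product: 11 ({[2,2',4,4',6,6'-hexakis(benzyloxy)-[1,1'-biphenyl]-3-yl]ethynyl}oxy)tri(propan-2-yl)silane, via lithium acetylide 9 (not isolated), via lithium ynolate 10 (not isolated)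
Conditions: LiN(SiMe3)2, THF, −78 °C; t-BuOOLi (from t-BuOOH + LiN(SiMe3)2), −78 → 0 °C; i-Pr3SiOTf, −78 → 0 °C
Reagents that add atoms: tert-butyl hydroperoxide, CC(C)(C)OO; triisopropylsilyl trifluoromethanesulfonate, CC(C)[Si](C(C)C)(C(C)C)OS(=O)(=O)C(F)(F)F
Why: Oxidation of a lithium acetylide by lithium tert-butyl peroxide (carbon attacks the peroxide oxygen, tert-butoxide leaves) gives ynolate 10, and the bulky silyl triflate silylates ynolates on oxygen to give the siloxyalkyne; the low temperature protects the benzyl ethers from the amide base.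

Step 7
Reactants: 12 3-ethoxycyclobut-2-en-1-one
Product: 13 3-(benzyloxy)cyclobut-2-en-1-one
Conditions: BnOH (3 equiv), camphorsulfonic acid (5 mol %), toluene, 40 °C, reduced pressure (removal of EtOH), anhydrous
Reagents that add atoms: benzyl alcohol, OCc1ccccc1
Why: Acid-catalysed exchange of a vinylogous ester (addition of the alcohol to C3 of the protonated enone, then loss of ethanol), driven by removal of ethanol; exclusion of water avoids hydrolysis to the 1,3-dione.

Step 8
Reactants: 11 ({[2,2',4,4',6,6'-hexakis(benzyloxy)-[1,1'-biphenyl]-3-yl]ethynyl}oxy)tri(propan-2-yl)silane; 13 3-(benzyloxy)cyclobut-2-en-1-one (1.5 equiv, added in portions)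
Product: 17 4,2',4',6',2'',4'',6''-heptakis(benzyloxy)-6-{[tri(propan-2-yl)silyl]oxy}-[1,1':3',1''-terphenyl]-2-ol, via vinylketene 14 (not isolated), via vinylcyclobutenone 15 (not isolated), via dienylketene 16 (not isolated)
Conditions: toluene (0.2 M), 80 → 110 °C, sealed tube, Ar
Reagents that add atoms: none
Why: Danheiser benzannulation, the closest known reaction type being the union of cyclobutenones with trialkylsiloxyalkynes to give resorcinol monosilyl ethers; the 3-alkoxy group of 13 extends it to a phloroglucinol. Heat opens 13 reversibly (4π electrocyclic) to vinylketene 14, whose carbonyl carbon is attacked by the aryl-bearing carbon of 11, the nucleophilic terminus of the oxygen-polarised alkyne, so that a regiospecific [2+2] cycloaddition gives 15. A second 4π opening gives dienylketene 16, and the isomer with the ketene carbon cis to the alkoxyvinyl group closes ring A by a thermal disrotatory 6π electrocyclisation to a cyclohexa-2,4-dienone that tautomerises irreversibly to the phenol. Ring A is thus closed by 6π electrocyclisation (bonds A1–A2 and A5–A6 from the [2+2] step, A2–A3 from the electrocyclisation), and the four-membered ring of 15 is only a relay. No stereocentre is set: the sp3 carbon of 15 is erased in 16, and the A1–B1 axis, which pre-exists as the aryl–alkynyl bond of 11, emerges racemic. The selectivity required is the orientation of the ketene–alkyne union, secured by the siloxy group, which places the silyl ether on A6, the ketene oxygen on A2 as the only free hydroxyl, and the benzyloxy group on A4. The unproductive isomer of 16 can only return to 15, the sp ketene carbon is slender enough to reach the alkyne carbon next to the di-ortho-substituted aryl group, and a low stationary concentration of 14 limits its dimerisation and acylation of the product phenol.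

Step 9
Reactants: 17 4,2',4',6',2'',4'',6''-heptakis(benzyloxy)-6-{[tri(propan-2-yl)silyl]oxy}-[1,1':3',1''-terphenyl]-2-ol
Product: 18 potassium 4,2',4',6',2'',4'',6''-heptakis(benzyloxy)-6-{[tri(propan-2-yl)silyl]oxy}-[1,1':3',1''-terphenyl]-2-yl sulfate
Conditions: SO3·pyridine (5 equiv), pyridine, 50 °C; then aq. KOH to pH 8, 0 °C
Reagents that add atoms: sulfur trioxide–pyridine complex, [O-]S(=O)(=O)[n+]1ccccc1; potassium hydroxide, [K+].[OH-]
Why: O-sulfonation of a phenol by an amine–sulfur trioxide complex; 17 has a single free hydroxyl, so the site is fixed by structure, and the resulting sulfate monoester salt is stable to base and chromatography.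

Step 10
Reactants: 18 potassium 4,2',4',6',2'',4'',6''-heptakis(benzyloxy)-6-{[tri(propan-2-yl)silyl]oxy}-[1,1':3',1''-terphenyl]-2-yl sulfate
Product: 19 potassium 4,2',4',6',2'',4'',6''-heptakis(benzyloxy)-6-hydroxy-[1,1':3',1''-terphenyl]-2-yl sulfate
Conditions: KHF2 (2 equiv), MeOH/THF, rt → 40 °C
Reagents that add atoms: none
Why: Fluoride cleavage of an aryl silyl ether (bifluoride in methanol is selective for phenolic silyl ethers); the sulfate monoester anion and the benzyl ethers are inert to it and the counter-ion stays potassium.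

Step 11
Reactants: 19 potassium 4,2',4',6',2'',4'',6''-heptakis(benzyloxy)-6-hydroxy-[1,1':3',1''-terphenyl]-2-yl sulfate
Product: 21 4,6,2',4',6',2'',4'',6''-octahydroxy-[1,1':3',1''-terphenyl]-2-yl hydrogen sulfate, via potassium salt 20 (not isolated)
Conditions: H2 (1 atm), Pd/C, THF/MeOH 1:1, rt, Ar handling; filter; then HCl (1.0 equiv, 0.05 M aq.), 0 °C; C18 desalting (cold H2O, then MeOH/H2O); lyophilise
Reagents that add atoms: none
Why: Catalytic hydrogenolysis of seven benzyl aryl ethers over palladium, which aryl sulfate monoester salts survive under neutral conditions; one equivalent of cold acid and immediate desalting should release the hydrogen sulfate form before acid solvolysis of the S–O bond can compete.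

## Compound list

1 | 1,3,5-tris(benzyloxy)benzene | C(Oc1cc(OCc2ccccc2)cc(OCc2ccccc2)c1)c1ccccc1 | starting material
2 | 1,3,5-tris(benzyloxy)-2-bromobenzene | Brc1c(OCc2ccccc2)cc(OCc2ccccc2)cc1OCc1ccccc1 | intermediate
3 | N-{[2,4,6-tris(benzyloxy)-3-bromophenyl]methylidene}-N-methylmethanaminium chloride | C[N+](C)=Cc1c(OCc2ccccc2)cc(OCc2ccccc2)c(Br)c1OCc1ccccc1.[Cl-] | intermediate
4 | 2,4,6-tris(benzyloxy)-3-bromobenzaldehyde | O=Cc1c(OCc2ccccc2)cc(OCc2ccccc2)c(Br)c1OCc1ccccc1 | intermediate
5 | [2,4,6-tris(benzyloxy)phenyl]lithium | [Li]c1c(OCc2ccccc2)cc(OCc2ccccc2)cc1OCc1ccccc1 | intermediate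
6 | [2,4,6-tris(benzyloxy)phenyl]boronic acid | OB(O)c1c(OCc2ccccc2)cc(OCc2ccccc2)cc1OCc1ccccc1 | intermediate
7 | 2,2',4,4',6,6'-hexakis(benzyloxy)-[1,1'-biphenyl]-3-carbaldehyde | O=Cc1c(OCc2ccccc2)cc(OCc2ccccc2)c(-c2c(OCc3ccccc3)cc(OCc3ccccc3)cc2OCc2ccccc2)c1OCc1ccccc1 | intermediate
8 | 2,2',4,4',6,6'-hexakis(benzyloxy)-3-ethynyl-1,1'-biphenyl | C#Cc1c(OCc2ccccc2)cc(OCc2ccccc2)c(-c2c(OCc3ccccc3)cc(OCc3ccccc3)cc2OCc2ccccc2)c1OCc1ccccc1 | intermediate
9 | {[2,2',4,4',6,6'-hexakis(benzyloxy)-[1,1'-biphenyl]-3-yl]ethynyl}lithium | [Li]C#Cc1c(OCc2ccccc2)cc(OCc2ccccc2)c(-c2c(OCc3ccccc3)cc(OCc3ccccc3)cc2OCc2ccccc2)c1OCc1ccccc1 | intermediate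
10 | lithium 2-[2,2',4,4',6,6'-hexakis(benzyloxy)-[1,1'-biphenyl]-3-yl]ethyn-1-olate | [Li+].[O-]C#Cc1c(OCc2ccccc2)cc(OCc2ccccc2)c(-c2c(OCc3ccccc3)cc(OCc3ccccc3)cc2OCc2ccccc2)c1OCc1ccccc1 | intermediate
11 | ({[2,2',4,4',6,6'-hexakis(benzyloxy)-[1,1'-biphenyl]-3-yl]ethynyl}oxy)tri(propan-2-yl)silane | CC(C)[Si](OC#Cc1c(OCc2ccccc2)cc(OCc2ccccc2)c(-c2c(OCc3ccccc3)cc(OCc3ccccc3)cc2OCc2ccccc2)c1OCc1ccccc1)(C(C)C)C(C)C | intermediate
12 | 3-ethoxycyclobut-2-en-1-one | CCOC1=CC(=O)C1 | starting material
13 | 3-(benzyloxy)cyclobut-2-en-1-one | O=C1C=C(OCc2ccccc2)C1 | intermediate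
14 | 3-(benzyloxy)buta-1,3-dien-1-one | O=C=CC(=C)OCc1ccccc1 | intermediate
15 | 4-[1-(benzyloxy)ethenyl]-2-[2,2',4,4',6,6'-hexakis(benzyloxy)-[1,1'-biphenyl]-3-yl]-3-{[tri(propan-2-yl)silyl]oxy}cyclobut-2-en-1-one (racemic) | O=C1C(c2c(OCc3ccccc3)cc(OCc3ccccc3)c(-c3c(OCc4ccccc4)cc(OCc4ccccc4)cc3OCc3ccccc3)c2OCc2ccccc2)=C(O[Si](C(C)C)(C(C)C)C(C)C)C1C(=C)OCc1ccccc1 | intermediate
16 | 5-(benzyloxy)-2-[2,2',4,4',6,6'-hexakis(benzyloxy)-[1,1'-biphenyl]-3-yl]-3-{[tri(propan-2-yl)silyl]oxy}hexa-1,3,5-trien-1-one (ketene carbon cis to the alkoxyvinyl group) | O=C=C(c1c(OCc2ccccc2)cc(OCc2ccccc2)c(-c2c(OCc3ccccc3)cc(OCc3ccccc3)cc2OCc2ccccc2)c1OCc1ccccc1)/C(O[Si](C(C)C)(C(C)C)C(C)C)=C\C(=C)OCc1ccccc1 | intermediate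
17 | 4,2',4',6',2'',4'',6''-heptakis(benzyloxy)-6-{[tri(propan-2-yl)silyl]oxy}-[1,1':3',1''-terphenyl]-2-ol (racemic axis) | Oc1cc(OCc2ccccc2)cc(O[Si](C(C)C)(C(C)C)C(C)C)c1-c1c(OCc2ccccc2)cc(OCc2ccccc2)c(-c2c(OCc3ccccc3)cc(OCc3ccccc3)cc2OCc2ccccc2)c1OCc1ccccc1 | intermediate
18 | potassium 4,2',4',6',2'',4'',6''-heptakis(benzyloxy)-6-{[tri(propan-2-yl)silyl]oxy}-[1,1':3',1''-terphenyl]-2-yl sulfate | [K+].[O-]S(=O)(=O)Oc1cc(OCc2ccccc2)cc(O[Si](C(C)C)(C(C)C)C(C)C)c1-c1c(OCc2ccccc2)cc(OCc2ccccc2)c(-c2c(OCc3ccccc3)cc(OCc3ccccc3)cc2OCc2ccccc2)c1OCc1ccccc1 | intermediate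
19 | potassium 4,2',4',6',2'',4'',6''-heptakis(benzyloxy)-6-hydroxy-[1,1':3',1''-terphenyl]-2-yl sulfate | [K+].[O-]S(=O)(=O)Oc1cc(OCc2ccccc2)cc(O)c1-c1c(OCc2ccccc2)cc(OCc2ccccc2)c(-c2c(OCc3ccccc3)cc(OCc3ccccc3)cc2OCc2ccccc2)c1OCc1ccccc1 | intermediate
20 | potassium 4,6,2',4',6',2'',4'',6''-octahydroxy-[1,1':3',1''-terphenyl]-2-yl sulfate | [K+].[O-]S(=O)(=O)Oc1cc(O)cc(O)c1-c1c(O)cc(O)c(-c2c(O)cc(O)cc2O)c1O | intermediate
21 | 4,6,2',4',6',2'',4'',6''-octahydroxy-[1,1':3',1''-terphenyl]-2-yl hydrogen sulfate | O=S(=O)(O)Oc1cc(O)cc(O)c1-c1c(O)cc(O)c(-c2c(O)cc(O)cc2O)c1O | target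

## Step count and least certain steps

Total step count: 11. Longest linear sequence: 9 steps (steps 1, 2, 4, 5, 6, 8, 9, 10 and 11); steps 3 and 7 are side branches.

Step 8 (key step). The ring opening of the vinylogous-ester cyclobutenone may need temperatures at which the siloxyalkyne isomerises to a silylketene or the vinylketene dimerises. The [2+2] union may also be slow at the alkyne carbon next to the di-ortho-substituted aryl group. The fallback generates the same vinylketene below room temperature by 1,4-dehydrochlorination instead of electrocyclic opening. It sets out from 11 and returns at 17. Addition–elimination of sodium benzyloxide on ethyl (E)-3-chlorobut-2-enoate should give ethyl (E)-3-(benzyloxy)but-2-enoate F1. Saponification gives (E)-3-(benzyloxy)but-2-enoic acid F2, and oxalyl chloride gives (E)-3-(benzyloxy)but-2-enoyl chloride F3. Slow addition of F3 and Et3N to 11 at 0–25 °C forms 14 in the presence of its trap; the adduct 15 is then heated at 80 °C to pass through 16 to 17.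

Step 7. The alcohol may open the strained ring by attack at the carbonyl group, or adventitious water may hydrolyse the vinylogous ester, and the exchange equilibrium may stall. The fallback sets out from 12 and returns at 13. Cold dilute aqueous acid hydrolyses 12 to cyclobutane-1,3-dione F4, whose acidic enol is O-benzylated under Mitsunobu conditions (BnOH, PPh3, diisopropyl azodicarboxylate).

Step 6. Oxidation of the crowded, electron-rich acetylide by the peroxide may be slow, silylation may occur on carbon to give a silylketene, and the siloxyalkyne may decompose on silica. The fallback reaches the same ynolate by a rearrangement instead of an oxidation. It sets out from 7 and returns at 11 through 10. Pinnick oxidation gives 2,2',4,4',6,6'-hexakis(benzyloxy)-[1,1'-biphenyl]-3-carboxylic acid F5, and MeI/K2CO3 gives methyl 2,2',4,4',6,6'-hexakis(benzyloxy)-[1,1'-biphenyl]-3-carboxylate F6. Kowalski homologation of F6 (LiCHBr2, then n-BuLi) should give 10, which is silylated as in step 6.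

Step 4. Protodeboronation of the 2,6-dialkoxyarylboronic acid may outrun transmetalation onto a crowded arylpalladium intermediate. The fallback avoids boron and cross-selectivity altogether. It sets out from 2 and returns at 7. Ullmann homocoupling of 2 (activated copper powder, DMF, 150 °C) gives 2,2',4,4',6,6'-hexakis(benzyloxy)-1,1'-biphenyl F7. Vilsmeier–Haack formylation of F7 with one equivalent of reagent should give 7, since the four free positions are equivalent and the first formyl group deactivates only its own ring; recovered F7 is recycled.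

Step 9. Sulfation of a phenol flanked by the crowded axis may be slow, and the forcing conditions then needed may cleave or shift the neighbouring silyl ether. The fallback sulfates the other, symmetry-equivalent ortho oxygen after the silicon has been removed. It sets out from 17 and returns at 20. Benzylation of 17 (BnBr, K2CO3, DMF) gives {[2,4,2',4',6',2'',4'',6''-octakis(benzyloxy)-[1,1':3',1''-terphenyl]-6-yl]oxy}tri(propan-2-yl)silane F8. Fluoride desilylation gives 4,6,2',4',6',2'',4'',6''-octakis(benzyloxy)-[1,1':3',1''-terphenyl]-2-ol F9, which tolerates forcing sulfation (SO3·NMe3, K2CO3, 80 °C) to potassium 4,6,2',4',6',2'',4'',6''-octakis(benzyloxy)-[1,1':3',1''-terphenyl]-2-yl sulfate F10. Hydrogenolysis of F10 gives 20, which is acidified as in step 11.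

## Further compounds

F1 | step 8 | ethyl (E)-3-(benzyloxy)but-2-enoate | CCOC(=O)/C=C(\C)OCc1ccccc1
F2 | step 8 | (E)-3-(benzyloxy)but-2-enoic acid | OC(=O)/C=C(\C)OCc1ccccc1
F3 | step 8 | (E)-3-(benzyloxy)but-2-enoyl chloride | ClC(=O)/C=C(\C)OCc1ccccc1
F4 | step 7 | cyclobutane-1,3-dione | O=C1CC(=O)C1
F5 | step 6 | 2,2',4,4',6,6'-hexakis(benzyloxy)-[1,1'-biphenyl]-3-carboxylic acid | OC(=O)c1c(OCc2ccccc2)cc(OCc2ccccc2)c(-c2c(OCc3ccccc3)cc(OCc3ccccc3)cc2OCc2ccccc2)c1OCc1ccccc1
F6 | step 6 | methyl 2,2',4,4',6,6'-hexakis(benzyloxy)-[1,1'-biphenyl]-3-carboxylate | COC(=O)c1c(OCc2ccccc2)cc(OCc2ccccc2)c(-c2c(OCc3ccccc3)cc(OCc3ccccc3)cc2OCc2ccccc2)c1OCc1ccccc1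
F7 | step 4 | 2,2',4,4',6,6'-hexakis(benzyloxy)-1,1'-biphenyl | c1c(OCc2ccccc2)cc(OCc2ccccc2)c(-c2c(OCc3ccccc3)cc(OCc3ccccc3)cc2OCc2ccccc2)c1OCc1ccccc1
F8 | step 9 | {[2,4,2',4',6',2'',4'',6''-octakis(benzyloxy)-[1,1':3',1''-terphenyl]-6-yl]oxy}tri(propan-2-yl)silane | CC(C)[Si](Oc1cc(OCc2ccccc2)cc(OCc2ccccc2)c1-c1c(OCc2ccccc2)cc(OCc2ccccc2)c(-c2c(OCc3ccccc3)cc(OCc3ccccc3)cc2OCc2ccccc2)c1OCc1ccccc1)(C(C)C)C(C)C
F9 | step 9 | 4,6,2',4',6',2'',4'',6''-octakis(benzyloxy)-[1,1':3',1''-terphenyl]-2-ol | Oc1cc(OCc2ccccc2)cc(OCc2ccccc2)c1-c1c(OCc2ccccc2)cc(OCc2ccccc2)c(-c2c(OCc3ccccc3)cc(OCc3ccccc3)cc2OCc2ccccc2)c1OCc1ccccc1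
F10 | step 9 | potassium 4,6,2',4',6',2'',4'',6''-octakis(benzyloxy)-[1,1':3',1''-terphenyl]-2-yl sulfate | [K+].[O-]S(=O)(=O)Oc1cc(OCc2ccccc2)cc(OCc2ccccc2)c1-c1c(OCc2ccccc2)cc(OCc2ccccc2)c(-c2c(OCc3ccccc3)cc(OCc3ccccc3)cc2OCc2ccccc2)c1OCc1ccccc1
A1 | alternative 1 | 1,3,5-tris(benzyloxy)-2,4-dibromobenzene | Brc1c(OCc2ccccc2)cc(OCc2ccccc2)c(Br)c1OCc1ccccc1
A2 | alternative 1 | [2,4-bis(benzyloxy)-6-(methoxymethoxy)phenyl]boronic acid | OB(O)c1c(OCOC)cc(OCc2ccccc2)cc1OCc1ccccc1
A3 | alternative 1 | 4,6,2',4',6',2'',4'',6''-octakis(benzyloxy)-2-(methoxymethoxy)-1,1':3',1''-terphenyl | COCOc1cc(OCc2ccccc2)cc(OCc2ccccc2)c1-c1c(OCc2ccccc2)cc(OCc2ccccc2)c(-c2c(OCc3ccccc3)cc(OCc3ccccc3)cc2OCc2ccccc2)c1OCc1ccccc1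
A4 | alternative 2 | 3,5-bis(benzyloxy)phenyl 2',4,4',6,6'-pentakis(benzyloxy)-3-iodo-[1,1'-biphenyl]-2-yl sulfate | O=S(=O)(Oc1cc(OCc2ccccc2)cc(OCc2ccccc2)c1)Oc1cc(OCc2ccccc2)c(-c2c(OCc3ccccc3)cc(OCc3ccccc3)cc2OCc2ccccc2)c(OCc2ccccc2)c1I
A5 | alternative 2 | 1,2,4,9,11-pentakis(benzyloxy)-2-aryl-substituted dibenzo[d,f][1,3,2]dioxathiepine 6,6-dioxide (cyclic sulfate bridging the A2 and B6 oxygens, ring C on B3) | O=S1(=O)Oc2cc(OCc3ccccc3)cc(OCc3ccccc3)c2-c2c(O1)cc(OCc3ccccc3)c(-c3c(OCc4ccccc4)cc(OCc4ccccc4)cc3OCc3ccccc3)c2OCc2ccccc2
A6 | alternative 3 | methyl 2-[2,2',4,4',6,6'-hexakis(benzyloxy)-[1,1'-biphenyl]-3-yl]-3,5-dioxohexanoate | COC(=O)C(C(=O)CC(C)=O)c1c(OCc2ccccc2)cc(OCc2ccccc2)c(-c2c(OCc3ccccc3)cc(OCc3ccccc3)cc2OCc2ccccc2)c1OCc1ccccc1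
A7 | alternative 3 | 2',4',6',2'',4'',6''-hexakis(benzyloxy)-[1,1':3',1''-terphenyl]-2,4,6-triol | Oc1cc(O)c(-c2c(OCc3ccccc3)cc(OCc3ccccc3)c(-c3c(OCc4ccccc4)cc(OCc4ccccc4)cc3OCc3ccccc3)c2OCc2ccccc2)c(O)c1
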